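## The problem

Epoxypholamin A (28) is a drim-7-ene decalin whose C9 carries, through the C11 methylene, a six-membered epoxyquinol. The ring has a C1'/C2' epoxide (C1' quaternary), a C3' ketone, a C4'=C5' alkene with a hydroxymethyl group on C4', and a C6' carbinol; a second primary alcohol sits on the 4α carbon C13 of the decalin. The four decalin stereocentres (4R, 5R, 9S, 10R) are those of the abietane resin acids, with C13 corresponding to the resin-acid carboxyl carbon, so this half can be bought; the C11–C1' bond and the ring must be made. The three ring stereocentres (1'S, 2'S, 6'R; epoxide oxygen trans to the C6' hydroxyl) are insulated from the decalin by a freely rotating methylene. Their absolute sense must therefore come from a reagent or from a centre placed in the ring, whereas within the ring C6' can control the epoxide. The epoxy enone does not tolerate strong base or nucleophiles, and the trisubstituted C7=C8 alkene excludes peracids and strong acid. A C6' carbinol flanked by two ring alkenes without the epoxide is a hydroquinone tautomer and aromatises, so the epoxide must precede C4'=C5'. The enabling feature is that the oxygens on C3' and C6' stand 1,4 to each other on either side of the C1'–C2' bond, the pattern left when dioxygen adds across the ends of a cyclohexa-1,3-diene C6'=C1'–C2'=C3'. Because C4' is trigonal in the target, a hydrogen-bearing stereocentre can be lodged there to steer that addition and be erased afterwards.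

## Retrosynthesis

**28 from 27.** The three O–Si bonds are cut. Silyl ethers are the only groups that can be removed at the end without base (buffered fluoride), which the epoxy enone requires. The tris-silyl ether 27 already contains every carbon and stereocentre.

**27 from 25.** The C4'=C5' π bond is removed, giving the saturated epoxy ketone 25 with a hydrogen-bearing C4'. Introducing this alkene last is forced, because with it in place before the epoxide the ring would tautomerise to a hydroquinone. The forward reaction must dehydrogenate a ketone whose only enolisable position is C4' without touching C7=C8 or the epoxide, which points to an enolate-based, oxidant-free method (via enolate 26).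

**25 from 24.** The two epoxide C–O bonds are cut to the enone 24. Compared with epoxidising an alkene before the ketone exists, the enone allows a nucleophilic oxidant that ignores the electron-rich C7=C8 bond. The C6' silyloxy group next to the attacked carbon C1' directs it to the opposite face, which is the relation the target needs.

**24 from 21.** The C6' silyl ether is removed (23), the C3' ketone is taken back to the carbinol (cis-diol 22), and the two hydroxyls are joined as the peroxide of 21. A one-step base-induced isomerisation of 21 to 23 would be shorter, but it must choose between two bridgehead hydrogens of similar accessibility. Reduction to 22 followed by allylic oxidation lets ring conformation, steric access and allyl-radical stability all select C3'.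

**21 from 20.** The C3'–O and C6'–O bonds are cut together, giving the diene 20 and dioxygen. Installing the two oxygens one at a time would require two separate regio- and stereoselective oxidations. The cycloaddition places both, cis, in one event and leaves the C1'=C2' alkene where the epoxide will go. The precursor has no ring oxygen and one ring stereocentre, C4', which must direct the oxygen to the opposite face.

**20 from 12 and 18.** The C11–C1' bond is cut to the primary iodide 12 (used as its zinc reagent 19) and the cross-conjugated dienyl triflate 18. This sp3–sp2 bond is preferred to C9–C11, which would require setting C9, and to building the ring onto the side chain, which would give no ring stereocontrol. Both partners arrive with their stereocentres complete, and the forward reaction is a Negishi coupling that must not isomerise the diene.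

**18 from 13.** The triflate comes from the (R)-enone 16 by kinetic α'-enolisation (17). The enone comes from the silyl enol ether 15 by dehydrogenation, and 15 from the prochiral ketone 14 (the silyl ether of 13) by enantioselective deprotonation. The single stereocentre is thus made from a mirror-symmetric ketone with a recoverable chiral amide, avoiding a longer chiral-pool sequence.

**12 from 6.** The C11–I bond is traced to the carboxylic acid 10 with one more carbon (via thiohydroxamate ester 11), because resin-acid degradation leaves a two-carbon chain on C9. The radical route is chosen because the γ,δ-unsaturated acid would iodolactonise with electrophilic iodine. The C8 methyl and the C7=C8 alkene of 9 are traced to the enol triflate 8, and this to the keto ester 6 (via enolate 7). This fixes the alkene position by kinetic enolisation, which dehydration of a C8 carbinol would not.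

**6 from 1.** The keto ester 6 comes from the keto acid 5 and the keto aldehyde 4, which result from cutting both double bonds of the ring C diene in the silyl ether 3. Levopimaric acid (1), reduced to 2 and silylated, supplies C4, C5, C9 and C10 with the correct configuration and the C13 oxygen. Its diene has C9 as an sp3 centre already, which abietic or dehydroabietic acid would not allow after cleavage.

## Roads not taken

**Alternative 1:** The cut is at the two epoxide C–O bonds of an epoxy quinone monoketal A2, going back to the quinone mono-hydrobenzoin ketal A1 made by oxidative dearomatisation of aromatic building blocks. In the forward step, tert-butyl hydroperoxide and base epoxidise the C1'=C2' alkene of A1, the face being chosen by the C2-symmetric ketal at C3', of the handedness that delivers the (1'R,2'S) epoxide.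
- Merits: the ring carbons are bought as an arene, C4'=C5' is present from the start, and no late dehydrogenation or photochemistry is needed.
- Weak points: in A2 the carbonyl is at C6' and the ketal at C3'. The target then requires reduction of the C6' ketone to the carbinol trans to the epoxide, whereas hydride normally enters anti to an epoxide and gives the cis isomer. It also requires hydrolysis of a hindered diaryl dioxolane next to the epoxide.
- Facial control rests on a ketal adjacent to the attacked carbon while the neighbouring carbon carries the bulky decalin substituent.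
- Comparison: this road is shorter on the ring side and avoids an sp3 organometallic coupling. The chosen plan sets against that a C6' configuration taken directly from the oxygen addition, an epoxide placed trans to it in a well-known sense, and no auxiliary to remove beside the epoxide.

**Alternative 2:** The cut is at C4'=C5', going back to the acyclic epoxy dienone A3, in which C6' bears a vinyl group and C3' a 2-(silyloxymethyl)vinyl ketone. In the forward step a second-generation Grubbs catalyst closes the ring to A4, which is the same compound as 27 of the chosen route.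
- Merits: the ring closure delivers the enone alkene directly, so the separate dehydrogenation of the chosen plan and its regiochemical risk disappear. In this respect the road is better.
- Merits: the stereocentres could be set by reagent-controlled epoxidation.
- Weak points: A3 contains a quaternary epoxide carbon bearing C11, a vinyl carbinol and an acyl group. It is at once an epoxy ketone and a polymerisable vinyl ketone.
- Its 1,1-disubstituted, electron-poor alkene is a reluctant metathesis partner next to a quaternary centre.
- The C6'/epoxide relation must be set on an open chain, and the linear sequence on the decalin grows.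
- Comparison: the chosen plan sets all three ring stereocentres on a rigid ring from one centre and assembles the skeleton in one coupling.

**Alternative 3:** The cuts are at C2'–C3', C1'–C6' and C5'–C6'. In the forward step the terminal alkyne A5 reacts with the pentacarbonylchromium carbene complex A6 in a Dötz benzannulation to give the 4-methoxyphenol A7.
- Merits: A5 could be made from an aldehyde such as 4 by one-carbon homologation, so the two-carbon chain left by ring C excision is used as it is. No decarboxylation to a C11 halide is needed, and fragment assembly is shorter than in the chosen plan.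
- The regiochemistry of the benzannulation with a terminal alkyne is reliable.
- Weak points: A7 is flat, so none of the three ring stereocentres exists yet. It would have to be oxidised to a quinone monoketal such as A1 and then meets all the problems of Alternative 1, with stoichiometric chromium added.
- Comparison: the chosen plan spends more steps on C11 but solves the stereochemical problem.

Key step: step 15

**Numbering and abbreviations.** Decalin carbons are C1–C10; C11 is the methylene on C9, C12 the methyl on C8, C13 the oxygenated 4α carbon, C14 the 4β methyl and C15 the 10β methyl. Ring carbons are C1'–C6' as in the target. "Natural decalin configuration" means 4α-CH2O, 4β-CH3, 5α-H, 9α-H (C11 β), 10β-CH3. TBS is tert-butyldimethylsilyl, TMS trimethylsilyl, Tf trifluoromethanesulfonyl.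

**Assumption 1.** The sense of the chiral-amide deprotonation of 14 is taken from 4-tert-butylcyclohexanone, for which the (R,R)-amide gives the (S)-enol silane. The (S,S)-amide is therefore specified for (R)-15; the antipodal amine would be used should the sense prove opposite.

**Assumption 2.** 4-(Hydroxymethyl)cyclohexanone (13) and levopimaric acid (1) are taken as catalogue compounds; 1 is handled under argon because its diene autoxidises.

## Route

Step 1
Reactants: 1 levopimaric acid
Product: 2 levopimarol (abieta-8(14),12-dien-18-ol, natural decalin configuration)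
Conditions: LiAlH4, THF, 0 °C to reflux
Reagents that add atoms: none
Why: Hydride reduction of the hindered tertiary carboxylic acid to the neopentyl alcohol is standard for resin acids; the homoannular diene and the four stereocentres are not touched.

Step 2
Reactants: 2 levopimarol
Product: 3 18-(tert-butyldimethylsilyloxy)abieta-8(14),12-diene
Conditions: TBSCl, imidazole, DMF, 25 °C
Reagents that add atoms: tert-butyldimethylsilyl chloride, CC(C)(C)[Si](C)(C)Cl
Why: Silylation of a primary alcohol; the ether has to survive ozone, chlorite, enolates, organozinc and singlet-oxygen chemistry and is removed with fluoride at the end.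

Step 3
Reactants: 3 18-(tert-butyldimethylsilyloxy)abieta-8(14),12-diene
Product: 4 13-(tert-butyldimethylsilyloxy)-8-oxo-12-nordrimane-11-carbaldehyde (natural decalin configuration)
Conditions: O3, pyridine, CH2Cl2, −78 °C
Reagents that add atoms: ozone, [O-][O+]=O
Why: Ozonolysis of both double bonds of the ring C diene excises five carbons and leaves the C8 ketone and a two-carbon aldehyde chain on C9. Pyridine turns the carbonyl oxides directly into carbonyl groups, so no peroxide accumulates, and C9 keeps its equatorial, thermodynamically preferred substituent.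

Step 4
Reactants: 4 13-(tert-butyldimethylsilyloxy)-8-oxo-12-nordrimane-11-carbaldehyde
Product: 5 13-(tert-butyldimethylsilyloxy)-8-oxo-12-nordrimane-11-carboxylic acid
Conditions: NaClO2, NaH2PO4, 2-methyl-2-butene, t-BuOH/H2O, 0–25 °C
Reagents that add atoms: sodium chlorite, [Na+].[O-]Cl=O
Why: Pinnick oxidation converts the aldehyde to the acid at buffered pH without enolising the ketone or cleaving the silyl ether.

Step 5
Reactants: 5 13-(tert-butyldimethylsilyloxy)-8-oxo-12-nordrimane-11-carboxylic acid
Product: 6 methyl 13-(tert-butyldimethylsilyloxy)-8-oxo-12-nordrimane-11-carboxylate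
Conditions: MeI, K2CO3, DMF, 25 °C
Reagents that add atoms: iodomethane, CI
Why: O-Alkylation of the carboxylate gives the open-chain methyl ester and masks the acidic proton before enolate chemistry.

Step 6
Reactants: 6 methyl 13-(tert-butyldimethylsilyloxy)-8-oxo-12-nordrimane-11-carboxylate
Product: 8 methyl 13-(tert-butyldimethylsilyloxy)-8-(trifluoromethanesulfonyloxy)-12-nordrim-7-ene-11-carboxylate, via lithium enolate 7 (not isolated)
Conditions: LiN(i-Pr)2, THF, −78 °C; then PhNTf2, −78 to 0 °C
Reagents that add atoms: N-phenylbis(trifluoromethanesulfonimide), O=S(=O)(N(c1ccccc1)S(=O)(=O)C(F)(F)F)C(F)(F)F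
Why: Kinetic deprotonation removes a C7 methylene hydrogen in preference to the hindered tertiary C9–H and the less acidic ester α-hydrogens. O-Triflation of the enolate then fixes the double bond between C7 and C8.

Step 7
Reactants: 8 methyl 13-(tert-butyldimethylsilyloxy)-8-(trifluoromethanesulfonyloxy)-12-nordrim-7-ene-11-carboxylate
Product: 9 methyl 13-(tert-butyldimethylsilyloxy)drim-7-ene-11-carboxylate
Conditions: MeZnCl, Pd(PPh3)4 (cat.), THF, 50 °C
Reagents that add atoms: methylzinc chloride, C[Zn]Cl
Why: Negishi coupling of the enol triflate installs the C12 methyl with the alkene position fixed; the methyl ester is inert to the organozinc.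

Step 8
Reactants: 9 methyl 13-(tert-butyldimethylsilyloxy)drim-7-ene-11-carboxylate
Product: 10 13-(tert-butyldimethylsilyloxy)drim-7-ene-11-carboxylic acid
Conditions: LiOH, THF/MeOH/H2O, 25 °C; then 1 M HCl to pH 4, 0 °C
Reagents that add atoms: lithium hydroxide, [Li+].[OH-]
Why: Saponification of an unhindered primary-chain ester; brief cold acidification avoids lactonisation onto C7=C8 and silyl ether cleavage.

Step 9
Reactants: 10 13-(tert-butyldimethylsilyloxy)drim-7-ene-11-carboxylic acid
Product: 12 11-iodo-13-(tert-butyldimethylsilyloxy)drim-7-ene, via Barton ester 11 (not isolated)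
Conditions: N-hydroxypyridine-2-thione, DCC, DMAP (cat.), CH2Cl2, 0 °C, dark; then CHI3, visible light, 25 °C
Reagents that add atoms: iodoform, IC(I)I
Why: Barton decarboxylative iodination: the thiohydroxamate ester fragments under light to the primary C11 radical, which takes iodine from iodoform faster than it can add to the C7=C8 alkene. No electrophilic iodine is present, so iodolactonisation is avoided.

Step 10
Reactants: 13 4-(hydroxymethyl)cyclohexanone
Product: 14 4-{[(tert-butyldimethylsilyl)oxy]methyl}cyclohexanone
Conditions: TBSCl, imidazole, CH2Cl2, 25 °C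
Reagents that add atoms: tert-butyldimethylsilyl chloride, CC(C)(C)[Si](C)(C)Cl
Why: Silylation of the primary alcohol gives the prochiral ketone and the group that later shields one face of the diene.

Step 11
Reactants: 14 4-{[(tert-butyldimethylsilyl)oxy]methyl}cyclohexanone
Product: 15 (R)-tert-butyldimethyl{[4-(trimethylsilyloxy)cyclohex-3-en-1-yl]methoxy}silane
Conditions: (S,S)-bis(1-phenylethyl)amine, n-BuLi, LiCl, THF, −78 °C; then TMSCl and 14 (in situ quench), −78 °C
Reagents that add atoms: chlorotrimethylsilane, C[Si](C)(C)Cl
Why: Enantioselective deprotonation of a 4-substituted cyclohexanone by a chiral lithium amide with internal silyl quench; the amide distinguishes the two enantiotopic axial α-hydrogens and so creates the C4' centre. The minor enantiomer later becomes a separable diastereomer after coupling to the enantiopure decalin.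

Step 12
Reactants: 15 (R)-tert-butyldimethyl{[4-(trimethylsilyloxy)cyclohex-3-en-1-yl]methoxy}silane
Product: 16 (R)-4-{[(tert-butyldimethylsilyl)oxy]methyl}cyclohex-2-en-1-one
Conditions: Pd(OAc)2 (10 mol %), O2 (1 atm), DMSO, 25 °C
Reagents that add atoms: none
Why: Saegusa–Ito oxidation in its catalytic aerobic form turns the regiodefined silyl enol ether into the enone under neutral conditions, so the γ-stereocentre is not epimerised.

Step 13
Reactants: 16 (R)-4-{[(tert-butyldimethylsilyl)oxy]methyl}cyclohex-2-en-1-one
Product: 18 (R)-4-{[(tert-butyldimethylsilyl)oxy]methyl}cyclohexa-1,5-dien-1-yl trifluoromethanesulfonate, via lithium dienolate 17 (not isolated)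
Conditions: LiN(i-Pr)2, THF, −78 °C; then PhNTf2, −78 to 0 °C
Reagents that add atoms: N-phenylbis(trifluoromethanesulfonimide), O=S(=O)(N(c1ccccc1)S(=O)(=O)C(F)(F)F)C(F)(F)F
Why: Kinetic α'-deprotonation of the enone gives the cross-conjugated dienolate without touching the γ-hydrogen at the stereocentre. O-Triflation then gives the dienyl triflate that already has the diene C6'=C1'–C2'=C3'.

Step 14
Reactants: 12 11-iodo-13-(tert-butyldimethylsilyloxy)drim-7-ene; 18 (R)-4-{[(tert-butyldimethylsilyl)oxy]methyl}cyclohexa-1,5-dien-1-yl trifluoromethanesulfonate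
Product: 20 (5R)-2-[13-(tert-butyldimethylsilyloxy)drim-7-en-11-yl]-5-{[(tert-butyldimethylsilyl)oxy]methyl}cyclohexa-1,3-diene, via alkylzinc iodide 19 (not isolated)
Conditions: Zn dust, LiCl, THF, 40 °C; then 18, PdCl2(dppf) (5 mol %), THF, 25–40 °C
Reagents that add atoms: none
Why: Zinc insertion into the primary iodide, then Negishi coupling: the triflate adds oxidatively to zerovalent palladium, the alkyl group is transferred from zinc, and reductive elimination forms C11–C1'. The bidentate ligand suppresses β-hydride elimination, and the mild temperature prevents 1,5-hydrogen shifts in the diene. No stereocentre is involved.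

Step 15
Reactants: 20 (5R)-2-[13-(tert-butyldimethylsilyloxy)drim-7-en-11-yl]-5-{[(tert-butyldimethylsilyl)oxy]methyl}cyclohexa-1,3-diene
Product: 21 endoperoxide: 5-[13-(tert-butyldimethylsilyloxy)drim-7-en-11-yl]-7-{[(tert-butyldimethylsilyl)oxy]methyl}-2,3-dioxabicyclo[2.2.2]oct-5-ene with the peroxide bridge anti to the silyloxymethyl group (3'R,4'S,6'R)
Conditions: O2, tetraphenylporphyrin (cat.), CH2Cl2, −78 °C, visible light
Reagents that add atoms: dioxygen, O=O
Why: Energy transfer from the excited porphyrin gives singlet oxygen, which adds suprafacially across the diene termini C3' and C6' in a concerted, possibly asynchronous [4+2] cycloaddition. The closest known reaction is the photooxygenation of α-phellandrene and other 5-substituted cyclohexa-1,3-dienes to 2,3-dioxabicyclo[2.2.2]oct-5-enes. The one new ring, the six-membered 1,2-dioxine that completes the bicycle, closes by cycloaddition with both C–O bonds made on the same face, so the cis relation of the two oxygens is fixed by the mechanism. The configuration of the new centres C3' and C6' is controlled by the existing centre at C4', whose silyloxymethyl group shields one face so that oxygen enters anti to it; C4' itself is not touched. The step needs facial selectivity and chemoselectivity for cycloaddition over ene reaction at C7=C8 and at the allylic hydrogens. The s-cis-locked diene reacts much faster than an isolated trisubstituted alkene, and low temperature with irradiation stopped once 20 is consumed protects the remainder. There is no regiochemical question because dioxygen is symmetric, and the C1'=C2' alkene that emerges is the site of the later epoxide. Any syn adduct is separable here and can be converged later.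

Step 16
Reactants: 21 endoperoxide (3'R,4'S,6'R)
Product: 22 cis-diol: (3'R,4'S,6'R)-1'-[13-(tert-butyldimethylsilyloxy)drim-7-en-11-yl]-4'-{[(tert-butyldimethylsilyl)oxy]methyl}cyclohex-1'-ene-3',6'-diol (both hydroxyls trans to the C4' substituent)
Conditions: thiourea, MeOH/CH2Cl2, 0–25 °C
Reagents that add atoms: none
Why: Thiourea reduces the O–O bond of bicyclic endoperoxides to the cis-1,4-diol under neutral conditions; the C–O bonds, both alkenes and the silyl ethers are untouched, so C3' and C6' keep their configuration.

Step 17
Reactants: 22 cis-diol (3'R,4'S,6'R)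
Product: 23 hydroxy enone: (4'S,6'R)-1'-[13-(tert-butyldimethylsilyloxy)drim-7-en-11-yl]-6'-hydroxy-4'-{[(tert-butyldimethylsilyl)oxy]methyl}cyclohex-1'-en-3'-one
Conditions: MnO2 (activated, excess), CH2Cl2, 25 °C
Reagents that add atoms: none
Why: Allylic oxidation with MnO2 should select the C3' carbinol for three concurring reasons. Allylic 1,2-strain with the C1' substituent holds the C6' hydroxyl pseudo-axial and hindered, while the trans C4' substituent holds the C3' hydroxyl pseudo-equatorial with its C–H aligned with the π system. In addition, hydrogen abstraction at C3' gives the more substituted allyl radical.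

Step 18
Reactants: 23 hydroxy enone (4'S,6'R)
Product: 24 (4'S,6'R)-1'-[13-(tert-butyldimethylsilyloxy)drim-7-en-11-yl]-6'-(tert-butyldimethylsilyloxy)-4'-{[(tert-butyldimethylsilyl)oxy]methyl}cyclohex-1'-en-3'-one
Conditions: TBSOTf, 2,6-lutidine, CH2Cl2, −78 °C
Reagents that add atoms: tert-butyldimethylsilyl trifluoromethanesulfonate, CC(C)(C)[Si](C)(C)OS(=O)(=O)C(F)(F)F
Why: The silyl triflate silylates the hindered allylic alcohol at low temperature without enolising the enone; the bulky ether then serves as the directing group for the epoxidation and protects C6' during enolate chemistry.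

Step 19
Reactants: 24 (4'S,6'R)-silyloxy enone
Product: 25 epoxy ketone: (1'R,2'S,4'S,6'R)-1'-[13-(tert-butyldimethylsilyloxy)drim-7-en-11-yl]-6'-(tert-butyldimethylsilyloxy)-4'-{[(tert-butyldimethylsilyl)oxy]methyl}-1',2'-epoxycyclohexan-3'-one (epoxide trans to the C6' oxygen)
Conditions: 30% aq H2O2, benzyltrimethylammonium hydroxide (cat.), THF, 0 °C
Reagents that add atoms: hydrogen peroxide, OO
Why: Weitz–Scheffer epoxidation: hydroperoxide adds to the β-carbon C1' on the face opposite the pseudo-axial C6' silyloxy group, and the enolate closes onto oxygen. C1' and C2' are therefore set trans to C6'–O, the known outcome for 4-silyloxycyclohexenones, and the nucleophilic oxidant leaves C7=C8 alone. Low temperature and short reaction time limit base-induced loss of silanol from C4'.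

Step 20
Reactants: 25 epoxy ketone (1'R,2'S,4'S,6'R)
Product: 27 tris(tert-butyldimethylsilyl) ether of epoxypholamin A, via lithium enolate 26 (not isolated)
Conditions: LiN(i-Pr)2, THF, −78 °C; then N-tert-butylbenzenesulfinimidoyl chloride, −78 °C
Reagents that add atoms: none
Why: Mukaiyama dehydrogenation: C4' is the only enolisable position, the enolate attacks sulfur, and the resulting sulfilimine undergoes syn elimination with a C5' hydrogen. Such eliminations run away from an oxygen-bearing carbon, so the endocyclic C4'=C5' enone is expected. No external oxidant is present, so C7=C8 and the epoxide are untouched, and the C4' stereocentre is erased as planned.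

Step 21
Reactants: 27 tris(tert-butyldimethylsilyl) ether of epoxypholamin A
Product: 28 epoxypholamin A (4R,5R,9S,10R,1'S,2'S,6'R)
Conditions: HF·pyridine, pyridine, THF, 0 to 25 °C
Reagents that add atoms: none
Why: Buffered fluoride cleaves the two primary and the one secondary silyl ether without the basic conditions that would open or rearrange the epoxy enone.

## Compound list

1 | levopimaric acid (abieta-8(14),12-dien-18-oic acid) | CC(C)C1=CC[C@H]2C(=C1)CC[C@H]1[C@](C)(C(=O)O)CCC[C@@]12C | starting material
2 | levopimarol (abieta-8(14),12-dien-18-ol) | CC(C)C1=CC[C@H]2C(=C1)CC[C@H]1[C@](C)(CO)CCC[C@@]12C | intermediate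
3 | 18-(tert-butyldimethylsilyloxy)abieta-8(14),12-diene | CC(C)C1=CC[C@H]2C(=C1)CC[C@H]1[C@](C)(CO[Si](C)(C)C(C)(C)C)CCC[C@@]12C | intermediate
4 | 13-(tert-butyldimethylsilyloxy)-8-oxo-12-nordrimane-11-carbaldehyde | O=C1CC[C@H]2[C@](C)(CO[Si](C)(C)C(C)(C)C)CCC[C@]2(C)[C@H]1CC=O | intermediate
5 | 13-(tert-butyldimethylsilyloxy)-8-oxo-12-nordrimane-11-carboxylic acid | O=C1CC[C@H]2[C@](C)(CO[Si](C)(C)C(C)(C)C)CCC[C@]2(C)[C@H]1CC(=O)O | intermediate
6 | methyl 13-(tert-butyldimethylsilyloxy)-8-oxo-12-nordrimane-11-carboxylate | O=C1CC[C@H]2[C@](C)(CO[Si](C)(C)C(C)(C)C)CCC[C@]2(C)[C@H]1CC(=O)OC | intermediate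
7 | lithium enolate of 6 with the C7=C8 double bond | [Li]OC1=CC[C@H]2[C@](C)(CO[Si](C)(C)C(C)(C)C)CCC[C@]2(C)[C@H]1CC(=O)OC | intermediate
8 | methyl 13-(tert-butyldimethylsilyloxy)-8-(trifluoromethanesulfonyloxy)-12-nordrim-7-ene-11-carboxylate | O=S(=O)(OC1=CC[C@H]2[C@](C)(CO[Si](C)(C)C(C)(C)C)CCC[C@]2(C)[C@H]1CC(=O)OC)C(F)(F)F | intermediate
9 | methyl 13-(tert-butyldimethylsilyloxy)drim-7-ene-11-carboxylate | CC1=CC[C@H]2[C@](C)(CO[Si](C)(C)C(C)(C)C)CCC[C@]2(C)[C@H]1CC(=O)OC | intermediate
10 | 13-(tert-butyldimethylsilyloxy)drim-7-ene-11-carboxylic acid | CC1=CC[C@H]2[C@](C)(CO[Si](C)(C)C(C)(C)C)CCC[C@]2(C)[C@H]1CC(=O)O | intermediate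
11 | 2-thioxopyridin-1(2H)-yl 13-(tert-butyldimethylsilyloxy)drim-7-ene-11-carboxylate (Barton ester) | CC1=CC[C@H]2[C@](C)(CO[Si](C)(C)C(C)(C)C)CCC[C@]2(C)[C@H]1CC(=O)On1ccccc1=S | intermediate
12 | 11-iodo-13-(tert-butyldimethylsilyloxy)drim-7-ene | CC1=CC[C@H]2[C@](C)(CO[Si](C)(C)C(C)(C)C)CCC[C@]2(C)[C@H]1CI | intermediate
13 | 4-(hydroxymethyl)cyclohexanone | O=C1CCC(CO)CC1 | starting material
14 | 4-{[(tert-butyldimethylsilyl)oxy]methyl}cyclohexanone | O=C1CCC(CO[Si](C)(C)C(C)(C)C)CC1 | intermediate
15 | (R)-tert-butyldimethyl{[4-(trimethylsilyloxy)cyclohex-3-en-1-yl]methoxy}silane | C[Si](C)(C)OC1=CC[C@H](CO[Si](C)(C)C(C)(C)C)CC1 | intermediate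
16 | (R)-4-{[(tert-butyldimethylsilyl)oxy]methyl}cyclohex-2-en-1-one | O=C1CC[C@@H](CO[Si](C)(C)C(C)(C)C)C=C1 | intermediate
17 | lithium (R)-4-{[(tert-butyldimethylsilyl)oxy]methyl}cyclohexa-1,5-dien-1-olate | [Li]OC1=CC[C@@H](CO[Si](C)(C)C(C)(C)C)C=C1 | intermediate
18 | (R)-4-{[(tert-butyldimethylsilyl)oxy]methyl}cyclohexa-1,5-dien-1-yl trifluoromethanesulfonate | O=S(=O)(OC1=CC[C@@H](CO[Si](C)(C)C(C)(C)C)C=C1)C(F)(F)F | intermediate
19 | [13-(tert-butyldimethylsilyloxy)drim-7-en-11-yl]zinc iodide | CC1=CC[C@H]2[C@](C)(CO[Si](C)(C)C(C)(C)C)CCC[C@]2(C)[C@H]1C[Zn]I | intermediate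
20 | (5R)-2-[13-(tert-butyldimethylsilyloxy)drim-7-en-11-yl]-5-{[(tert-butyldimethylsilyl)oxy]methyl}cyclohexa-1,3-diene | CC1=CC[C@H]2[C@](C)(CO[Si](C)(C)C(C)(C)C)CCC[C@]2(C)[C@H]1CC1=CC[C@@H](CO[Si](C)(C)C(C)(C)C)C=C1 | intermediate
21 | 5-[13-(tert-butyldimethylsilyloxy)drim-7-en-11-yl]-7-{[(tert-butyldimethylsilyl)oxy]methyl}-2,3-dioxabicyclo[2.2.2]oct-5-ene, peroxide anti to the C7 substituent (3'R,4'S,6'R) | CC1=CC[C@H]2[C@](C)(CO[Si](C)(C)C(C)(C)C)CCC[C@]2(C)[C@H]1CC1=C[C@H]2OO[C@@H]1C[C@H]2CO[Si](C)(C)C(C)(C)C | intermediate
22 | (3'R,4'S,6'R)-1'-[13-(tert-butyldimethylsilyloxy)drim-7-en-11-yl]-4'-{[(tert-butyldimethylsilyl)oxy]methyl}cyclohex-1'-ene-3',6'-diol | CC1=CC[C@H]2[C@](C)(CO[Si](C)(C)C(C)(C)C)CCC[C@]2(C)[C@H]1CC1=C[C@@H](O)[C@H](CO[Si](C)(C)C(C)(C)C)C[C@H]1O | intermediate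
23 | (4'S,6'R)-1'-[13-(tert-butyldimethylsilyloxy)drim-7-en-11-yl]-6'-hydroxy-4'-{[(tert-butyldimethylsilyl)oxy]methyl}cyclohex-1'-en-3'-one | CC1=CC[C@H]2[C@](C)(CO[Si](C)(C)C(C)(C)C)CCC[C@]2(C)[C@H]1CC1=CC(=O)[C@H](CO[Si](C)(C)C(C)(C)C)C[C@H]1O | intermediate
24 | (4'S,6'R)-1'-[13-(tert-butyldimethylsilyloxy)drim-7-en-11-yl]-6'-(tert-butyldimethylsilyloxy)-4'-{[(tert-butyldimethylsilyl)oxy]methyl}cyclohex-1'-en-3'-one | CC1=CC[C@H]2[C@](C)(CO[Si](C)(C)C(C)(C)C)CCC[C@]2(C)[C@H]1CC1=CC(=O)[C@H](CO[Si](C)(C)C(C)(C)C)C[C@H]1O[Si](C)(C)C(C)(C)C | intermediate
25 | (1'R,2'S,4'S,6'R)-1',2'-epoxy ketone, epoxide trans to the C6' silyloxy group | CC1=CC[C@H]2[C@](C)(CO[Si](C)(C)C(C)(C)C)CCC[C@]2(C)[C@H]1C[C@@]12O[C@@H]1C(=O)[C@H](CO[Si](C)(C)C(C)(C)C)C[C@H]2O[Si](C)(C)C(C)(C)C | intermediate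
26 | lithium enolate of 25 (C3'–O–Li, C3'=C4') | CC1=CC[C@H]2[C@](C)(CO[Si](C)(C)C(C)(C)C)CCC[C@]2(C)[C@H]1C[C@@]12O[C@@H]1C(O[Li])=C(CO[Si](C)(C)C(C)(C)C)C[C@H]2O[Si](C)(C)C(C)(C)C | intermediate
27 | tris(tert-butyldimethylsilyl) ether of epoxypholamin A | CC1=CC[C@H]2[C@](C)(CO[Si](C)(C)C(C)(C)C)CCC[C@]2(C)[C@H]1C[C@@]12O[C@@H]1C(=O)C(CO[Si](C)(C)C(C)(C)C)=C[C@H]2O[Si](C)(C)C(C)(C)C | intermediate
28 | epoxypholamin A | CC1=CC[C@H]2[C@](C)(CO)CCC[C@]2(C)[C@H]1C[C@@]12O[C@@H]1C(=O)C(CO)=C[C@H]2O | target

## Step count and risks

Total: 21 steps. The longest linear sequence is 17 steps, from 1 to 28 through steps 1–9 and 14–21; the ring fragment takes steps 10–13.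

**Step 15 (key step).** Facial selectivity may be only moderate, because a single silyloxymethyl group on C4' shields its face incompletely. Ene reaction at C7=C8 or at the allylic hydrogens of the diene, and oxidative aromatisation of the diene, may also compete. The fallback keeps the cycloaddition but replaces face control by stereoconvergence, which is possible because C4' is later erased.
- Starting from 20, the syn adduct, the C3',C6'-bis-epimeric endoperoxide F1, is carried on separately.
- Thiourea gives the all-cis diol F2, and MnO2 gives the 6'-epi hydroxy enone F3.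
- Mitsunobu inversion at C6' (4-nitrobenzoic acid, PPh3, diisopropyl azodicarboxylate) gives the 4-nitrobenzoate F4 with the natural C6' configuration.
- K2CO3 in methanol returns the material to 23. The C4' centre of this series is the same as in the main line, since both adducts come from the same (5R)-diene.

**Step 17.** Oxidation may take place at the C6' carbinol as well, or run on to the enedione, if the conformational bias of 22 is weaker than expected. The fallback changes the mechanism: Kornblum–DeLaMare isomerisation of the endoperoxide 21 with a tertiary amine (Et3N or 1,4-diazabicyclo[2.2.2]octane, CH2Cl2) leads directly to 23. Here the outcome depends on base access to the two bridgehead hydrogens in the rigid bicycle and not on the conformation of a diol. This fallback sets out from 21, returns at 23 and makes no compound outside the list (F0).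

**Step 20.** The lithium enolate 26 may expel silanolate from the exocyclic carbon (β-elimination). C–S bond formation at the fully substituted enolate carbon may be slow, or the syn elimination may turn toward the exocyclic methylene. The fallback sets out from 25: internal-quench silylation (LiN(i-Pr)2 with TMSCl present, −78 °C) gives the trimethylsilyl enol ether F5 without a free enolate lifetime. Saegusa–Ito oxidation with Pd(OAc)2 in MeCN then gives 27.

**Step 14.** Zinc insertion or transmetalation at the β-branched C11 may be sluggish, leading to protodemetalation or homocoupling, and palladium hydride may shift the diene double bonds. The fallback is a B-alkyl Suzuki–Miyaura coupling, setting out from 12 and returning at 20. Iodine–lithium exchange (t-BuLi, Et2O, −78 °C) and trapping with 9-methoxy-9-borabicyclo[3.3.1]nonane give the lithium borinate F6. This is coupled with 18 using PdCl2(dppf), AsPh3 and Cs2CO3 in DMF/H2O at 25 °C.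

## Further compounds

F1 | step 15 | syn endoperoxide, peroxide bridge on the same face as the C4' silyloxymethyl group (C3',C6'-bis-epimer of 21) | CC1=CC[C@H]2[C@](C)(CO[Si](C)(C)C(C)(C)C)CCC[C@]2(C)[C@H]1CC1=C[C@@H]2OO[C@H]1C[C@H]2CO[Si](C)(C)C(C)(C)C
F2 | step 15 | all-cis diol (C3',C6'-bis-epimer of 22) | CC1=CC[C@H]2[C@](C)(CO[Si](C)(C)C(C)(C)C)CCC[C@]2(C)[C@H]1CC1=C[C@H](O)[C@H](CO[Si](C)(C)C(C)(C)C)C[C@@H]1O
F3 | step 15 | 6'-epi hydroxy enone (C6' epimer of 23) | CC1=CC[C@H]2[C@](C)(CO[Si](C)(C)C(C)(C)C)CCC[C@]2(C)[C@H]1CC1=CC(=O)[C@H](CO[Si](C)(C)C(C)(C)C)C[C@@H]1O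
F4 | step 15 | 4-nitrobenzoate of 23 (natural C6' configuration) | CC1=CC[C@H]2[C@](C)(CO[Si](C)(C)C(C)(C)C)CCC[C@]2(C)[C@H]1CC1=CC(=O)[C@H](CO[Si](C)(C)C(C)(C)C)C[C@H]1OC(=O)c1ccc(cc1)[N+](=O)[O-]
F0 | step 17 | none | none
F5 | step 20 | trimethylsilyl enol ether of 25 (C3'–OTMS, C3'=C4') | CC1=CC[C@H]2[C@](C)(CO[Si](C)(C)C(C)(C)C)CCC[C@]2(C)[C@H]1C[C@@]12O[C@@H]1C(O[Si](C)(C)C)=C(CO[Si](C)(C)C(C)(C)C)C[C@H]2O[Si](C)(C)C(C)(C)C
F6 | step 14 | lithium B-[13-(tert-butyldimethylsilyloxy)drim-7-en-11-yl]-B-methoxy-9-borabicyclo[3.3.1]nonane borinate | CC1=CC[C@H]2[C@](C)(CO[Si](C)(C)C(C)(C)C)CCC[C@]2(C)[C@H]1C[B-]1(OC)C2CCCC1CCC2.[Li+]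
A1 | alternative 1 | 2-[13-(tert-butyldimethylsilyloxy)drim-7-en-11-yl]-5-{[(tert-butyldimethylsilyl)oxy]methyl}-1,4-benzoquinone 4-(trans-1,2-diphenylethylene ketal) (C6' carbonyl, C3' ketal; configuration of the hydrobenzoin unit not encoded in the SMILES of A1 and A2) | CC1=CC[C@H]2[C@](C)(CO[Si](C)(C)C(C)(C)C)CCC[C@]2(C)[C@H]1CC1=CC3(OC(c4ccccc4)C(c4ccccc4)O3)C(CO[Si](C)(C)C(C)(C)C)=CC1=O
A2 | alternative 1 | C1',C2'-epoxide of A1 | CC1=CC[C@H]2[C@](C)(CO[Si](C)(C)C(C)(C)C)CCC[C@]2(C)[C@H]1C[C@@]12O[C@@H]1C3(OC(c4ccccc4)C(c4ccccc4)O3)C(CO[Si](C)(C)C(C)(C)C)=CC2=O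
A3 | alternative 2 | acyclic epoxy dienone with a vinyl group on C6' (silyl ether) and a 2-(silyloxymethyl)vinyl ketone at C3' | CC1=CC[C@H]2[C@](C)(CO[Si](C)(C)C(C)(C)C)CCC[C@]2(C)[C@H]1C[C@]1(O[C@@H]1C(=O)C(=C)CO[Si](C)(C)C(C)(C)C)[C@@H](C=C)O[Si](C)(C)C(C)(C)C
A4 | alternative 2 | tris(tert-butyldimethylsilyl) ether of epoxypholamin A (identical with 27) | CC1=CC[C@H]2[C@](C)(CO[Si](C)(C)C(C)(C)C)CCC[C@]2(C)[C@H]1C[C@@]12O[C@@H]1C(=O)C(CO[Si](C)(C)C(C)(C)C)=C[C@H]2O[Si](C)(C)C(C)(C)C
A5 | alternative 3 | 11-ethynyl-13-(tert-butyldimethylsilyloxy)drim-7-ene | CC1=CC[C@H]2[C@](C)(CO[Si](C)(C)C(C)(C)C)CCC[C@]2(C)[C@H]1CC#C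
A6 | alternative 3 | pentacarbonyl{methoxy[3-(tert-butyldimethylsilyloxy)prop-1-en-2-yl]carbene}chromium, (CO)5Cr=C(OMe)C(=CH2)CH2OTBS | COC(C(=C)CO[Si](C)(C)C(C)(C)C)=[Cr](=C=O)(=C=O)(=C=O)(=C=O)=C=O
A7 | alternative 3 | 2-[13-(tert-butyldimethylsilyloxy)drim-7-en-11-yl]-4-methoxy-5-{[(tert-butyldimethylsilyl)oxy]methyl}phenol | CC1=CC[C@H]2[C@](C)(CO[Si](C)(C)C(C)(C)C)CCC[C@]2(C)[C@H]1Cc1cc(OC)c(CO[Si](C)(C)C(C)(C)C)cc1O
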